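**Plan**

Skeleton numbering used throughout: C1 CH–O-angelate, C2 CH2, C3 CH–O-tiglate, C4 C(CH3), C5 CH, C6 C=O, C7 =CH, C8 =C(CH3), C9 CH, C10 CH, C11 C(CH3)2.
Retrosynthesis: the two esters are removed and the enone is taken back to a C6 carbinol with a C8 exocyclic alkene; the cycloheptane is opened at C10–C11 (aldol) and C1–C11 (acyl coupling); the bicyclo[3.1.1]heptane is cut at C10–C5 and C9–C4 (ketene plus alkene); the chain is cut at C2–C3 and C6–C7 (two aldol additions).
Enabling feature: the cyclobutane C4–C5–C10–C9, spanned by the bridge C6–C7–C8, is a 3,7-dimethylocta-2,6-dienoyl chain when read C10–C9–C8–C7–C6–C5–C4–C3; its vinylketene (C10=C9 conjugated to C8) can add across C5=C4.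
Forward: a vinylogous aldol and an acetate aldol build the chain; step 10 closes the six-membered ring and the cyclobutanone together; a reductive aldol at C10 closes the seven-membered ring; deoxygenation, the two esters and the C6 enone follow.
Stereochemistry: C6 (catalyst-set, later erased) steers the cycloaddition face by allylic 1,3-strain and so fixes C4, C5 and C9; C3 comes from the catalytic thioacetate aldol; C10 from delivery of C11 by the arm; C1 from hydride delivery from the C3 oxygen.

Key step: step 10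

Remark (numbering): chain locants of acyclic intermediates run from the carboxyl carbon, which is skeleton C10; chain C5 is skeleton C6 and chain C8 is skeleton C3.
Remark (assumption): in steps 2 and 6 the enantiomer of the chiral controller is taken to be the one that gives the configuration drawn; the antipode is equally accessible if the sense is opposite.
Remark (assumption): amine dehydrochlorination of the (2E)-3-methyl-2-enoyl chloride is taken to remove a proton from the C8 methyl group cis to the carbonyl, so the cycloadduct is drawn with an exocyclic C8=CH2; the double bond moves to C7=C8 only at the enone stage.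
Remark (assumption): tert-butyl 3-methylbut-2-enoate is treated as a purchasable ester.

**Route**

Step 1
Reactants: 1 tert-butyl 3-methylbut-2-enoate
Product: 2 tert-butyl[(1-tert-butoxy-3-methylbuta-1,3-dien-1-yl)oxy]dimethylsilane (silyl dienol ether)
Conditions: LiN(i-Pr)2, THF, −78 °C; TBSCl, DMPU, −78 °C to rt
Reagents that add atoms: tert-butyl(chloro)dimethylsilane, CC(C)(C)[Si](C)(C)Cl
Why: γ-Deprotonation of the enoate and O-silylation of the extended enolate (silyl ketene acetal formation) should give the dienol ether needed as the vinylogous nucleophile.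

Step 2
Reactants: 2 silyl dienol ether; 3 3-methylbut-2-enal
Product: 5 tert-butyl (2E,5S)-5-hydroxy-3,7-dimethylocta-2,6-dienoate, via trichlorosilyl ether 4 (not isolated)
Conditions: SiCl4 (1.1 equiv), (S,S)-N,N'-dimethyl-N,N'-bis(3,5-dimethyl-4-oxido-3,5-dihydro-4H-dinaphtho[2,1-d:1',2'-f][1,3,2]diazaphosphepin-4-yl)pentane-1,5-diamine (5 mol %), CH2Cl2, −78 °C; aqueous NaHCO3
Reagents that add atoms: none
Why: A vinylogous Mukaiyama aldol addition under chiral Lewis-base activation of SiCl4 should join the γ-carbon of the dienolate to the aldehyde (C7–C6), with the catalyst fixing C6 as S and the enoate expected as the (2E) isomer.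

Step 3
Reactants: 5 hydroxy ester
Product: 6 tert-butyl (2E,5S)-5-(tert-butyldimethylsilyloxy)-3,7-dimethylocta-2,6-dienoate
Conditions: TBSCl, imidazole, DMF, rt
Reagents that add atoms: tert-butyl(chloro)dimethylsilane, CC(C)(C)[Si](C)(C)Cl
Why: O-Silylation of the secondary allylic alcohol installs the bulky C6 group that later steers the cycloaddition.

Step 4
Reactants: 6 silyl ether
Product: 8 tert-butyl (2E,5S,6E)-5-(tert-butyldimethylsilyloxy)-3,7-dimethyl-8-oxoocta-2,6-dienoate, via allylic alcohol 7 (not isolated)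
Conditions: SeO2 (0.3 equiv), t-BuOOH (3 equiv), CH2Cl2, rt; then MnO2, CH2Cl2, rt
Reagents that add atoms: tert-butyl hydroperoxide, CC(C)(C)OO (oxygen passed on through catalytic selenium dioxide, O=[Se]=O)
Why: Riley allylic oxidation (ene reaction then 2,3-sigmatropic shift) is expected to attack the (E)-methyl of the electron-richer trisubstituted C5=C4 alkene and not the enoate, and MnO2 then takes the allylic alcohol to the (E)-enal, so the remaining C4 methyl stays cis to C6.

Step 5
Reactants: 9 S-ethyl ethanethioate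
Product: 10 [1-(ethylsulfanyl)ethenyl]oxy(trimethyl)silane (silyl ketene thioacetal)
Conditions: LiN(i-Pr)2, THF, −78 °C; Me3SiCl
Reagents that add atoms: chlorotrimethylsilane, C[Si](C)(C)Cl
Why: Enolisation of the thioester and O-silylation (silyl ketene thioacetal formation) provide the acetate nucleophile.

Step 6
Reactants: 8 enal; 10 silyl ketene thioacetal
Product: 12 tert-butyl (2E,5S,6E,8R)-5-(tert-butyldimethylsilyloxy)-10-(ethylsulfanyl)-8-hydroxy-3,7-dimethyl-10-oxodeca-2,6-dienoate, via trimethylsilyl ether 11 (not isolated)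
Conditions: Sn(OTf)2 (20 mol %), (R)-1-methyl-2-[(naphthalen-1-ylamino)methyl]pyrrolidine (22 mol %), EtCN, −78 °C, slow addition; then 1 M aqueous citric acid, THF
Reagents that add atoms: none
Why: A catalytic asymmetric Mukaiyama aldol addition should form C2–C3 and set C3 as R under catalyst control, the remote C6 centre having little say, and mild acid then cleaves the trimethylsilyl ether.

Step 7
Reactants: 12 β-hydroxy thioester
Product: 13 tert-butyl (2E,5S,6E,8R)-5-(tert-butyldimethylsilyloxy)-10-(ethylsulfanyl)-3,7-dimethyl-10-oxo-8-(triethylsilyloxy)deca-2,6-dienoate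
Conditions: Et3SiCl, imidazole, CH2Cl2, 0 °C
Reagents that add atoms: chlorotriethylsilane, CC[Si](CC)(CC)Cl
Why: O-Silylation with the more labile triethylsilyl group allows the C3 oxygen to be freed later while the C6 silyl ether stays.

Step 8
Reactants: 13 tert-butyl ester
Product: 15 (2E,5S,6E,8R)-5-(tert-butyldimethylsilyloxy)-10-(ethylsulfanyl)-3,7-dimethyl-10-oxo-8-(triethylsilyloxy)deca-2,6-dienoic acid, via trimethylsilyl ester 14 (not isolated)
Conditions: Me3SiOTf, 2,6-lutidine, CH2Cl2, 0 °C to rt; then aqueous pH 5 buffer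
Reagents that add atoms: none
Why: Silyl-triflate-mediated cleavage of the tert-butyl ester (loss of isobutene to the silyl ester, hydrolysed on work-up) should free the acid without touching the thioester or the silyl ethers.

Step 9
Reactants: 15 dienoic acid
Product: 16 (2E,5S,6E,8R)-5-(tert-butyldimethylsilyloxy)-10-(ethylsulfanyl)-3,7-dimethyl-10-oxo-8-(triethylsilyloxy)deca-2,6-dienoyl chloride
Conditions: 1-chloro-N,N,2-trimethylprop-1-en-1-amine, CH2Cl2, 0 °C to rt; used crude
Reagents that add atoms: 1-chloro-N,N,2-trimethylprop-1-en-1-amine, CC(C)=C(Cl)N(C)C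
Why: Acyl chloride formation with the neutral chloroenamine avoids free HCl, which could ionise the two allylic silyl ethers.

Step 10
Reactants: 16 dienoyl chloride
Product: 18 bicyclo[3.1.1]heptan-6-one cycloadduct (C10 ketone; C8 exocyclic methylene; C6 OTBS; C4 methyl plus thioester arm), via vinylketene 17 (not isolated)
Conditions: Et3N (5 equiv), toluene, reflux, slow addition of 16 at high dilution
Reagents that add atoms: none
Why: Et3N removes HCl across C9 and the C8 methyl group to give vinylketene 17, whose electrophilic central carbon C10 bonds to the less substituted alkene carbon C5 while positive charge builds at the fully substituted C4, which then closes onto the ketene α-carbon C9 (asynchronous ketene–alkene [2+2] cycloaddition). The closest known reaction is the intramolecular vinylketene–alkene cycloaddition of geranoyl-type chlorides to 2-methylidenebicyclo[3.1.1]heptan-6-ones. The six-membered ring C5–C6–C7–C8–C9–C10 closes through C10–C5 and the cyclobutanone C4–C5–C10–C9 through C9–C4, the three-atom tether and the alkene polarity allowing only this bridged (crossed) mode and not a fused one. C4 is set by suprafacial transfer of the (E)-alkene geometry (methyl on the side of the C6–C8 bridge, arm on the side of C10), and C5 and C9 follow from the alkene face that is attacked. That face is fixed by C6, because allylic 1,3-strain against the C4 methyl holds the C6 hydrogen in the alkene plane, so the tether and the silyloxy group lie on opposite faces and the ketene arrives anti to the silyloxy group. The step needs this facial selectivity and enough alkene nucleophilicity despite two allylic oxygens; the C3 centre can exert only weak 1,2-induction against the C6 control, and any adduct from deprotonation at C7 (ring double bond C7=C8) would converge at step 19.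

Step 11
Reactants: 18 cycloadduct thioester
Product: 19 isopropenyl ketone (arm C3H(OTES)–C2H2–C1(=O)–C(CH3)=CH2; core as in 18)
Conditions: CH2=C(CH3)MgBr, ZnBr2, THF, 0 °C; then 18, PdCl2(PPh3)2 (5 mol %), toluene, rt
Reagents that add atoms: isopropenylmagnesium bromide, C=C(C)[Mg]Br (transmetallated in the flask to isopropenylzinc bromide, C=C(C)[Zn]Br)
Why: Fukuyama coupling (palladium-catalysed acylation of an organozinc halide by a thioester) should form the C1–C11 bond while the organozinc leaves the cyclobutanone untouched.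

Step 12
Reactants: 19 isopropenyl ketone
Product: 21 tricyclic β-hydroxy ketone (C1 ketone; C10 hydroxyl on the outer face; C11 on the face of the C4 arm), via copper enolate 20 (not isolated)
Conditions: [(Ph3P)CuH]6 (0.5 equiv), toluene, −40 to 0 °C; aqueous NH4Cl
Reagents that add atoms: none
Why: In this reductive aldol cyclisation, conjugate hydride transfer gives the C11 enolate regiospecifically and turns the methylene into the second C11 methyl, and the enolate, tethered to the arm on C4, can reach the C10 carbonyl only from the arm face, closing the seven-membered ring with the hydroxyl pointing outward.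

Step 13
Reactants: 21 tricyclic β-hydroxy ketone
Product: 22 C10 methyl oxalate of 21
Conditions: ClC(O)CO2Me, DMAP (cat), pyridine, CH2Cl2, 0 °C to rt
Reagents that add atoms: methyl chlorooxoacetate, COC(=O)C(=O)Cl
Why: Acylation of the tertiary cyclobutanol with the very reactive oxalyl half-ester chloride prepares it for radical C–O cleavage, and elimination cannot compete because C5 and C9 are bridgeheads and C11 is quaternary.

Step 14
Reactants: 22 methyl oxalate
Product: 23 tricyclic ketone with hydrogen at C10 (C1 ketone; C3 OTES; C6 OTBS; C8 methylidene)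
Conditions: Bu3SnH (5 equiv, 0.5 M), AIBN (cat), toluene, 110 °C
Reagents that add atoms: none
Why: In this radical deoxygenation of a tertiary methyl oxalate, the C10 radical can take hydrogen only on the outer face because the seven-membered ring holds C11 on the inner face, which gives the C10 configuration of the target, and the high stannane concentration should outrun fragmentation of the cyclobutyl radical.

Step 15
Reactants: 23 tricyclic ketone
Product: 24 β-hydroxy ketone with free C3 hydroxyl (C1 ketone; C6 OTBS)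
Conditions: PPTS (cat), MeOH–CH2Cl2, 0 °C
Reagents that add atoms: none
Why: Acid-catalysed methanolysis should remove the secondary triethylsilyl ether selectively in the presence of the more robust tert-butyldimethylsilyl ether.

Step 16
Reactants: 24 β-hydroxy ketone
Product: 26 C3 tiglate with free C1 hydroxyl trans to the C3 oxygen (C6 OTBS; C8 methylidene), via hemiacetal 25 (not isolated)
Conditions: (E)-2-methylbut-2-enal (8 equiv), SmI2 (0.3 equiv), THF, −10 °C
Reagents that add atoms: (E)-2-methylbut-2-enal, C/C=C(\C)C=O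
Why: In this Evans–Tishchenko reduction the C3 hydroxyl forms a samarium-bound hemiacetal with the aldehyde and passes its hydride to the C1 carbonyl through a six-membered transition state from the face of the C3 oxygen, which should give the C1 alcohol trans to C3 and leave the C3 oxygen as its tiglate.

Step 17
Reactants: 26 mono-tiglate
Product: 27 C1 angelate, C3 tiglate, C6 OTBS
Conditions: (Z)-2-methylbut-2-enoic acid, 2,4,6-trichlorobenzoyl chloride, Et3N, toluene, rt; then 26, 80 °C
Reagents that add atoms: (Z)-2-methylbut-2-enoic acid, C/C=C(/C)C(=O)O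
Why: Yamaguchi esterification through the mixed anhydride, run without DMAP, should acylate the hindered C1 alcohol while the (Z)-geometry of the angelate survives.

Step 18
Reactants: 27 diester silyl ether
Product: 28 C1 angelate, C3 tiglate, C6 alcohol
Conditions: HF·pyridine, pyridine, THF, 0 °C to rt
Reagents that add atoms: none
Why: Fluoride-mediated desilylation should free the C6 alcohol without touching the two unsaturated esters.

Step 19
Reactants: 28 diester alcohol
Product: 30 target diester (1R,3R,4R,5R,9R,10S), via exocyclic enone 29 (not isolated)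
Conditions: Dess–Martin periodinane, CH2Cl2, rt; aqueous work-up; then Et3N, CH2Cl2, rt
Reagents that add atoms: none
Why: Dess–Martin oxidation gives the β,γ-unsaturated C6 ketone, and amine-mediated tautomerisation through the dienol should move the exocyclic double bond into conjugation at C7=C8, which removes the C6 stereocentre and completes the enone.

**Compound list**

1 | tert-butyl 3-methylbut-2-enoate | CC(C)=CC(=O)OC(C)(C)C | starting material
2 | tert-butyl[(1-tert-butoxy-3-methylbuta-1,3-dien-1-yl)oxy]dimethylsilane | C=C(C)C=C(OC(C)(C)C)O[Si](C)(C)C(C)(C)C | intermediate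
3 | 3-methylbut-2-enal | CC(C)=CC=O | starting material
4 | tert-butyl (2E,5S)-3,7-dimethyl-5-(trichlorosilyloxy)octa-2,6-dienoate | CC(C)(C)OC(=O)/C=C(\C)C[C@H](O[Si](Cl)(Cl)Cl)C=C(C)C | intermediate
5 | tert-butyl (2E,5S)-5-hydroxy-3,7-dimethylocta-2,6-dienoate | CC(C)(C)OC(=O)/C=C(\C)C[C@H](O)C=C(C)C | intermediate
6 | tert-butyl (2E,5S)-5-(tert-butyldimethylsilyloxy)-3,7-dimethylocta-2,6-dienoate | CC(C)(C)OC(=O)/C=C(\C)C[C@H](O[Si](C)(C)C(C)(C)C)C=C(C)C | intermediate
7 | tert-butyl (2E,5S,6E)-5-(tert-butyldimethylsilyloxy)-8-hydroxy-3,7-dimethylocta-2,6-dienoate | CC(C)(C)OC(=O)/C=C(\C)C[C@H](O[Si](C)(C)C(C)(C)C)/C=C(\C)CO | intermediate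
8 | tert-butyl (2E,5S,6E)-5-(tert-butyldimethylsilyloxy)-3,7-dimethyl-8-oxoocta-2,6-dienoate | CC(C)(C)OC(=O)/C=C(\C)C[C@H](O[Si](C)(C)C(C)(C)C)/C=C(\C)C=O | intermediate
9 | S-ethyl ethanethioate | CCSC(C)=O | starting material
10 | [1-(ethylsulfanyl)ethenyl]oxy(trimethyl)silane | C=C(O[Si](C)(C)C)SCC | intermediate
11 | tert-butyl (2E,5S,6E,8R)-5-(tert-butyldimethylsilyloxy)-10-(ethylsulfanyl)-3,7-dimethyl-10-oxo-8-(trimethylsilyloxy)deca-2,6-dienoate | CC(C)(C)OC(=O)/C=C(\C)C[C@H](O[Si](C)(C)C(C)(C)C)/C=C(\C)[C@H](O[Si](C)(C)C)CC(=O)SCC | intermediate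
12 | tert-butyl (2E,5S,6E,8R)-5-(tert-butyldimethylsilyloxy)-10-(ethylsulfanyl)-8-hydroxy-3,7-dimethyl-10-oxodeca-2,6-dienoate | CC(C)(C)OC(=O)/C=C(\C)C[C@H](O[Si](C)(C)C(C)(C)C)/C=C(\C)[C@H](O)CC(=O)SCC | intermediate
13 | tert-butyl (2E,5S,6E,8R)-5-(tert-butyldimethylsilyloxy)-10-(ethylsulfanyl)-3,7-dimethyl-10-oxo-8-(triethylsilyloxy)deca-2,6-dienoate | CC(C)(C)OC(=O)/C=C(\C)C[C@H](O[Si](C)(C)C(C)(C)C)/C=C(\C)[C@H](O[Si](CC)(CC)CC)CC(=O)SCC | intermediate
14 | trimethylsilyl (2E,5S,6E,8R)-5-(tert-butyldimethylsilyloxy)-10-(ethylsulfanyl)-3,7-dimethyl-10-oxo-8-(triethylsilyloxy)deca-2,6-dienoate | C[Si](C)(C)OC(=O)/C=C(\C)C[C@H](O[Si](C)(C)C(C)(C)C)/C=C(\C)[C@H](O[Si](CC)(CC)CC)CC(=O)SCC | intermediate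
15 | (2E,5S,6E,8R)-5-(tert-butyldimethylsilyloxy)-10-(ethylsulfanyl)-3,7-dimethyl-10-oxo-8-(triethylsilyloxy)deca-2,6-dienoic acid | OC(=O)/C=C(\C)C[C@H](O[Si](C)(C)C(C)(C)C)/C=C(\C)[C@H](O[Si](CC)(CC)CC)CC(=O)SCC | intermediate
16 | (2E,5S,6E,8R)-5-(tert-butyldimethylsilyloxy)-10-(ethylsulfanyl)-3,7-dimethyl-10-oxo-8-(triethylsilyloxy)deca-2,6-dienoyl chloride | O=C(Cl)/C=C(\C)C[C@H](O[Si](C)(C)C(C)(C)C)/C=C(\C)[C@H](O[Si](CC)(CC)CC)CC(=O)SCC | intermediate
17 | S-ethyl (3R,4E,6S)-6-(tert-butyldimethylsilyloxy)-4-methyl-8-methylidene-10-oxo-3-(triethylsilyloxy)deca-4,9-dienethioate (vinylketene) | O=C=CC(=C)C[C@H](O[Si](C)(C)C(C)(C)C)/C=C(\C)[C@H](O[Si](CC)(CC)CC)CC(=O)SCC | intermediate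
18 | bicyclo[3.1.1]heptan-6-one cycloadduct: C10 ketone bridge; C4 bridge with CH3 (side of the C6–C8 bridge) and arm C3H(OTES)–C2H2–C1(=O)SEt (side of C10); C6 OTBS; C8 exocyclic CH2; C3 R, C4 R, C5 R, C6 S, C9 R | CCSC(=O)C[C@@H](O[Si](CC)(CC)CC)[C@@]1(C)[C@@H]2[C@@H](O[Si](C)(C)C(C)(C)C)CC(=C)[C@H]1C2=O | intermediate
19 | isopropenyl ketone: 18 with the arm C3H(OTES)–C2H2–C1(=O)–C(CH3)=CH2 | C=C(C)C(=O)C[C@@H](O[Si](CC)(CC)CC)[C@@]1(C)[C@@H]2[C@@H](O[Si](C)(C)C(C)(C)C)CC(=C)[C@H]1C2=O | intermediate
20 | copper enolate of 19, arm C3H(OTES)–C2H2–C1(OCu)=C11(CH3)2 (triphenylphosphine on copper not drawn) | CC(C)=C(O[Cu])C[C@@H](O[Si](CC)(CC)CC)[C@@]1(C)[C@@H]2[C@@H](O[Si](C)(C)C(C)(C)C)CC(=C)[C@H]1C2=O | intermediate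
21 | tricyclic β-hydroxy ketone: C1 ketone, C3 OTES, C6 OTBS, C8 exocyclic CH2, C10 OH on the outer face, C11 (CMe2) on the face of the C4 arm | O=C1C[C@@H](O[Si](CC)(CC)CC)[C@@]2(C)[C@@H]3[C@@H](O[Si](C)(C)C(C)(C)C)CC(=C)[C@H]2[C@]3(O)C1(C)C | intermediate
22 | C10 methyl oxalate of 21 | O=C1C[C@@H](O[Si](CC)(CC)CC)[C@@]2(C)[C@@H]3[C@@H](O[Si](C)(C)C(C)(C)C)CC(=C)[C@H]2[C@]3(OC(=O)C(=O)OC)C1(C)C | intermediate
23 | tricyclic ketone: 21 with hydrogen in place of the C10 hydroxyl (outer face) | O=C1C[C@@H](O[Si](CC)(CC)CC)[C@@]2(C)[C@@H]3[C@@H](O[Si](C)(C)C(C)(C)C)CC(=C)[C@H]2[C@@H]3C1(C)C | intermediate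
24 | β-hydroxy ketone: 23 with free C3 hydroxyl | O=C1C[C@@H](O)[C@@]2(C)[C@@H]3[C@@H](O[Si](C)(C)C(C)(C)C)CC(=C)[C@H]2[C@@H]3C1(C)C | intermediate
25 | C3 hemiacetal of 24 with (E)-2-methylbut-2-enal (samarium alkoxide, drawn as the neutral hemiacetal) | O=C1C[C@@H](OC(O)/C(C)=C/C)[C@@]2(C)[C@@H]3[C@@H](O[Si](C)(C)C(C)(C)C)CC(=C)[C@H]2[C@@H]3C1(C)C | intermediate
26 | C3 tiglate, C1 alcohol (C1 R, hydroxyl trans to the C3 oxygen), C6 OTBS, C8 exocyclic CH2 | O[C@@H]1C[C@@H](OC(=O)/C(C)=C/C)[C@@]2(C)[C@@H]3[C@@H](O[Si](C)(C)C(C)(C)C)CC(=C)[C@H]2[C@@H]3C1(C)C | intermediate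
27 | C1 angelate, C3 tiglate, C6 OTBS, C8 exocyclic CH2 | C/C=C(/C)C(=O)O[C@@H]1C[C@@H](OC(=O)/C(C)=C/C)[C@@]2(C)[C@@H]3[C@@H](O[Si](C)(C)C(C)(C)C)CC(=C)[C@H]2[C@@H]3C1(C)C | intermediate
28 | C1 angelate, C3 tiglate, C6 alcohol, C8 exocyclic CH2 | C/C=C(/C)C(=O)O[C@@H]1C[C@@H](OC(=O)/C(C)=C/C)[C@@]2(C)[C@@H]3[C@@H](O)CC(=C)[C@H]2[C@@H]3C1(C)C | intermediate
29 | C1 angelate, C3 tiglate, C6 ketone with C8 exocyclic CH2 (β,γ-unsaturated ketone) | C/C=C(/C)C(=O)O[C@@H]1C[C@@H](OC(=O)/C(C)=C/C)[C@@]2(C)[C@@H]3C(=O)CC(=C)[C@H]2[C@@H]3C1(C)C | intermediate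
30 | target: C1 angelate, C3 tiglate, C6 ketone, C7=C8 (1R,3R,4R,5R,9R,10S in skeleton numbering) | C/C=C(/C)C(=O)O[C@@H]1C[C@@H](OC(=O)/C(C)=C/C)[C@@]2(C)[C@@H]3C(=O)C=C(C)[C@H]2[C@@H]3C1(C)C | target

**Step count**

Total: 19 steps. Longest linear sequence: 18 steps (steps 1–4 and 6–19, from 1 to 30); step 5 is a one-step side branch.

**Steps most likely to fail**

Step 12. Protonation of the copper enolate (plain 1,4-reduction) or 1,2-reduction of the cyclobutanone may win over the hindered seven-membered aldol closure. The fallback sets out from 19 and comes back at 21. RhCl(PPh3)3-catalysed 1,4-hydrosilylation with Et3SiH gives the tetrasubstituted triethylsilyl enol ether F3, an isolable C11 nucleophile. BF3·OEt2 at −78 °C then activates the C10 ketone for an intramolecular Mukaiyama aldol addition from the arm face, and aqueous work-up gives 21.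

Step 16. Hydride transfer may fail with the conjugated aldehyde, through its samarium-mediated reduction or slow hemiacetal formation at the hindered C3 hydroxyl, or the acyl group may wander to the C1 oxygen. The fallback sets out from 24 and comes back at 26. The same samarium-catalysed reduction is run with propanal, whose hemiacetal is the better hydride donor, and gives the C3 propanoate with free C1 hydroxyl F4. Et3SiOTf and 2,6-lutidine silylate the C1 hydroxyl to give the C1 triethylsilyl ether C3 propanoate F5. i-Bu2AlH at −78 °C removes the propanoate to give the C3 alcohol F6. (E)-2-Methylbut-2-enoic acid with 2,4,6-trichlorobenzoyl chloride, Et3N and DMAP acylates C3 to give the C3 tiglate C1 triethylsilyl ether F7. PPTS in MeOH removes the triethylsilyl group and gives 26.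

Step 10. The cycloaddition may be outrun by oligomerisation of the vinylketene, because the C5=C4 alkene is flanked by two silyloxy-bearing carbons and is a weaker nucleophile than in simple geranoyl chlorides. The fallback sets out from 16 and comes back at 18. Pyrrolidine (1 equiv) and Et3N at −78 °C convert the acid chloride into the pyrrolidine amide F1. Tf2O and 2,4,6-collidine in 1,2-dichloroethane then give, by O-triflation and loss of a proton from the C8 methyl group, the vinylketeniminium triflate, a much stronger electrophile than the ketene. It closes the same two bonds (C10–C5, C9–C4) to the cyclobutaniminium triflate F2, which aqueous NaHCO3 hydrolyses to 18.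

Further compounds
F1 | step 10 | pyrrolidine amide of acid 15 | O=C(/C=C(\C)C[C@H](O[Si](C)(C)C(C)(C)C)/C=C(\C)[C@H](O[Si](CC)(CC)CC)CC(=O)SCC)N1CCCC1
F2 | step 10 | cyclobutaniminium triflate (18 with C10=N+ pyrrolidinium in place of the C10 carbonyl) | CCSC(=O)C[C@@H](O[Si](CC)(CC)CC)[C@@]1(C)[C@@H]2[C@@H](O[Si](C)(C)C(C)(C)C)CC(=C)[C@H]1C2=[N+]1CCCC1.[O-]S(=O)(=O)C(F)(F)F
F3 | step 12 | triethylsilyl enol ether of 19 (arm C3H(OTES)–C2H2–C1(OSiEt3)=C11(CH3)2) | CC(C)=C(O[Si](CC)(CC)CC)C[C@@H](O[Si](CC)(CC)CC)[C@@]1(C)[C@@H]2[C@@H](O[Si](C)(C)C(C)(C)C)CC(=C)[C@H]1C2=O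
F4 | step 16 | C3 propanoate with free C1 hydroxyl (trans), C6 OTBS | O[C@@H]1C[C@@H](OC(=O)CC)[C@@]2(C)[C@@H]3[C@@H](O[Si](C)(C)C(C)(C)C)CC(=C)[C@H]2[C@@H]3C1(C)C
F5 | step 16 | C1 triethylsilyl ether, C3 propanoate, C6 OTBS | CC[Si](CC)(CC)O[C@@H]1C[C@@H](OC(=O)CC)[C@@]2(C)[C@@H]3[C@@H](O[Si](C)(C)C(C)(C)C)CC(=C)[C@H]2[C@@H]3C1(C)C
F6 | step 16 | C1 triethylsilyl ether, C3 alcohol, C6 OTBS | CC[Si](CC)(CC)O[C@@H]1C[C@@H](O)[C@@]2(C)[C@@H]3[C@@H](O[Si](C)(C)C(C)(C)C)CC(=C)[C@H]2[C@@H]3C1(C)C
F7 | step 16 | C1 triethylsilyl ether, C3 tiglate, C6 OTBS | CC[Si](CC)(CC)O[C@@H]1C[C@@H](OC(=O)/C(C)=C/C)[C@@]2(C)[C@@H]3[C@@H](O[Si](C)(C)C(C)(C)C)CC(=C)[C@H]2[C@@H]3C1(C)C
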